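If G stays near its solubility while solid E feeds it, the share of J at a reading depends on how many lifetimes of J fit into the reading time.

| setting | dusk | winter | dawn |
|---|---|---|---|
| E | 5.0 × 10⁻⁴ M | 5.0 × 10⁻⁴ M | 5.0 × 10⁻⁴ M |
| temperature | 35 °C | 50 °C | 20 °C |
| time | 15 s | 15 s | 15 s |

    G → J (k1 = 0.0705 s⁻¹, Ea1 = 81.0 kJ mol⁻¹)
    2 G → Q (k2 = 143 M⁻¹ s⁻¹, Ea2 = 41.0 kJ mol⁻¹)
    E ⇌ G, rate k3*(cs3 - [G]) while solid is left; crystals form when [G] > cs3 (cs3 = 0.14 mM, k3 = 0.601 s⁻¹)
    G → D (k4 = 9.76 × 10⁻⁵ s⁻¹, Ea4 = 105 kJ mol⁻¹)
    J → Z (k5 = 0.211 s⁻¹, Ea5 = 81.0 kJ mol⁻¹)
    (constants at 35 °C)

- percent here means E units held: one Q counts as two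
- a step written with two of one species runs at k times the square of its concentration and takes two of it each time
- E is a solid; its amount is given per volume of the solution
- the list of constants is for 35 °C, to be carried to other temperatures by the activation energies
- at the start none of E is in solution
- what has only dissolved of E counts as not reacted

1. which flask leads in share of J in all that became J or Q or Z ("all alike" within 1.5 percentage points) (dusk / winter / dawn / all alike)
2. share of J in all that became J or Q or Z, dusk
3. share of J in all that became J or Q or Z, winter
4. share of J in all that became J or Q or Z, dawn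

Write kJ, kQ and kZ for the constants of G → J, 2 G → Q and J → Z at a flask's temperature, c for the solubility, t for the reading time, and y for the share asked.

1. Rank kZ first in the warm flasks. With G level, J + Z grows steadily while J relaxes, so y = f·s, with s = (1 − e⁻ⁿ)/n. Once n is large, y falls as 1/kZ, so any error in kZ passes straight into y.

2. Rank c next. It enters through the selectivity f = kJ/(kJ + 2kQ·c), so an error in c moves y less than in proportion.

3. Rank the dissolving coefficient lower: its inverse, 1.66 s, the time G takes to come to its level, is shorter than the reading time of 15 s. Ignore the step to D, since at 35 °C its constant is far smaller than that of G → J. The charge exceeds c, so solid stands beside G at first; assume for this reckoning that the level lasts through the reading.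

4. Now reckon. At dawn 0.628 is the turnover count n = kZ·t, the number of mean lifetimes of J inside the reading time. At dusk n is 3.17, in winter 13.7.

5. Take f at G = c: 44.2% at dawn, 63.8% at dusk, 78.4% in winter. At dawn the order of rank turns: a small relative error in c reaches y multiplied by 0.558, one in kZ multiplied by 0.281, so c weighs more than kZ in the dawn flask.

6. Commit: y is 32.8% at dawn, 19.3% at dusk, 5.71% in winter.

The forecast names dawn, with 22.4% at dusk, 6.4% in winter and 35.8% at dawn, and sees “J held down by its conversion to Z, which is far faster when warm”.

The simulation gives dawn as leader, with 22.4% at dusk, 6.24% in winter and 35.8% at dawn. My reckoning stands lower in each flask. In the winter flask E is down to 0% at 15.0 s and G to 13.2%, from 17.5% at 7.50 s, so the level I assumed did not last there.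

At dawn, at 15.0 s, G is made and used at a ratio of 1.00, while J is made 2.33 times faster than it is used up. So the dawn flask holds G level and J still climbing. Now read the dawn flask at 40 s: n becomes 1.67, and with the same f, y comes to 21.5%. The simulated neighbour gives 22.8%.

The constants used here were drawn at random within sensible limits; what happens was integrated by code.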